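The ratio I carry is double product over mono adduct, divided by the free reagent. I assume the starting material takes reagent in two steps, first to a mono adduct, then to double product. What is not double product I count as mono adduct. Alder is the asked flask, followed so far.

| setting | alder | birch | flask |
|---|---|---|---|
| starting material | 0.20 M | 0.30 M | 0.20 M |
| reagent | 0.40 M | 0.40 M | 0.400 M |
| temperature | 50 °C | 50 °C | 50 °C |
| remark | the very flask that is asked about, followed so far | run made earlier |  |
| time |  |  | 2.0 d |

alder run (percent of the starting material charged)

| time / h | double product / % |
|---|---|
| 3.00 | 31.3 |
| 10.0 | 31.7 |
| 15.0 | 31.5 |
| 25.0 | 31.4 |
| 40.0 | 31.4 |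
| 50.0 | 31.4 |

birch run (percent of the starting material charged)

| time / min | double product / % |
|---|---|
| 8.00 | 20.1 |
| 20.0 | 19.8 |
| 40.0 | 17.5 |
| 60.0 | 16.1 |
| 80.0 | 16.5 |
| 120 | 15.3 |

(each reading ± 0.5 percentage points)

- what is taken out of double product is counted as made
- additions bring no volume worth counting
- the earlier runs do not show what temperature does; that part of a forecast is a guess

- east: at 2.0 d raise the temperature by 20 K, then wait 15 h
- south: at 2.0 d take out 90 % of the double product then present, then wait 15 h
- south-east: at 2.0 d add reagent, 50.0 % of the amount charged, then wait 15 h
- north-east: change nothing and wait 15 h more

* double product, in percent of the starting material first charged, at 2.0 d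
* which option adds most double product ("none" when 2 percentage points or less is all one gets) (east / south / south-east / north-east / none)
* double product present, with what was taken out counted in, in percent of the starting material first charged, after east
* double product present, with what was taken out counted in, in percent of the starting material first charged, after north-east

Two extremes can be done in the head. With no way back, this flask, at 2.00 reagent per starting material, ends at 100 % double product. With no second step, it ends as mono adduct with half of the reagent free. The readings lie between. Alder stands flat near 31.5 % from 3.00 h on. Birch falls from 20.1 % to 15.3 %, so double product goes back. I read alder as an end state, with 34.3 % of its reagent free. That gives Q, the equilibrium constant, the ratio above with free reagent taken as that fraction of the charge: 3.35 /M. As a check on a different charge, Q puts birch at 15.3 %, and its last reading is 15.3 %.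

So I expect 31.5 % now, and the same after north-east. Q also prices the options. Added reagent reaches 50.1 %, and taking out reaches 47.1 %, a little less. The runs give me no number for heat.

The forecast says 31.4 % now, south-east as best, 30.5 % after east and 31.4 % after north-east. On heat it says: “Heating is a guess, probably a small shift”.

The flask gives 31.6 % at 2.0 d and 31.6 % after north-east. South-east is best and adds 18 percentage points, south adds 16 points, and east ends at 17.9 %, a change of −14 points.

    starting material + reagent → mono adduct (k = 0.0101 /M/s, Ea = 73.0 kJ/mol)
    reagent + mono adduct ⇌ double product (K = 3.40 /M, k = 0.0113 /M/s, Ea = 72.0 kJ/mol, ΔH = −43.0 kJ/mol)
    starting material + mono adduct → side product (k = 1.85 × 10⁻⁴ /M/s, Ea = 68.0 kJ/mol)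
    (constants at 50 °C)

A run of this flask without the reverse step reaches 99.1 % instead of 31.6 % at 2.0 d, so the way back holds this flask down. Reckoned the same way, the 17.9 % after east reads as 1.33 /M, against the 3.35 /M I read from alder at 50 °C, and the forecast stood 13 points too high there. A neighbour flask is the same flask with 1.6 M of reagent. There I take free reagent as the charge less two shares of starting material, and Q gives 80.1 %. The computed result is 80.7 %.

All runs were generated by integration for an exercise; scatter was added.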